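**Retrosynthetic overview**

1. The strategy rests on central ring C and its four oxygens: the ether to ring B at C-1 flanked by hydroxyls at C-2 and C-6, and the ether to ring D at C-4. C-1 and C-6 with their oxygens map onto a 1,2-dioxygenated alkyne, and C-2 to C-5 onto a 3-aryloxy vinylketene.
2. Key disconnection: after desilylation and hydrogenolysis of nine benzyl ethers, ring C is cut at C-1–C-2 and C-5–C-6 into the A–B aryloxy(triisopropylsilyloxy)acetylene and the 3-(D–E aryloxy)cyclobutenone (vinylketene–alkyne benzannulation).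
3. The alkyne comes from the A–B phenol via its (E)-1,2-dichlorovinyl ether, acetylide oxidation and O-silylation. The cyclobutenone comes from the D–E phenol and 3-chlorocyclobutenone; chloride replaces ethoxide as leaving group because a phenoxide cannot drive ethoxide out of a vinylogous ester.
4. Each dimer phenol comes from copper-catalysed coupling of a phenol with an ortho-bromobenzaldehyde followed by Dakin oxidation, which places the free hydroxyl next to the new diaryl ether.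
5. Ring order: rings A, B, D and E are bought as benzylated arenes; ring C is the only ring made, and it is made last.

Key step: step 13

Remark: rings are lettered A to E from the 3,5-dihydroxyphenoxy end, rings B to E are numbered from the carbon whose ether oxygen points towards ring A, and the three benzylated arenes used as starting materials are taken as catalogue compounds.

**Route**

Step 1
Reactants: 1 3,5-bis(benzyloxy)benzaldehyde
Product: 2 2-bromo-3,5-bis(benzyloxy)benzaldehyde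
Conditions: NBS, MeCN, 0 °C to rt, dark
Reagents that add atoms: N-bromosuccinimide, O=C1CCC(=O)N1Br
Why: Electrophilic aromatic bromination (SEAr) should go to C-2, which is para to one benzyloxy group and ortho to the other, because C-4 between the two ethers is the more hindered site, as is the rule for 3,5-dialkoxybenzaldehydes.

Step 2
Reactants: 2 2-bromo-3,5-bis(benzyloxy)benzaldehyde; 3 3,5-bis(benzyloxy)phenol
Product: 4 3,5-bis(benzyloxy)-2-[3,5-bis(benzyloxy)phenoxy]benzaldehyde (A–B aldehyde)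
Conditions: CuI (10 mol %), picolinic acid (20 mol %), K3PO4, DMSO, 90 °C
Reagents that add atoms: none
Why: Ullmann-type copper-catalysed diaryl ether coupling, in which the ortho-formyl group activates the flanked C–Br bond and the phenol partner has no ortho substituent.

Step 3
Reactants: 4 A–B aldehyde
Product: 6 3,5-bis(benzyloxy)-2-[3,5-bis(benzyloxy)phenoxy]phenol (A–B phenol; its aryl group is called the A–B aryl below), via A–B aryl formate 5 (not isolated)
Conditions: mCPBA, CH2Cl2, 0 °C to rt; aq. Na2S2O3/NaHCO3 wash; then K2CO3 (cat.), MeOH, rt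
Reagents that add atoms: 3-chloroperoxybenzoic acid, OOC(=O)c1cccc(Cl)c1
Why: Dakin-type Baeyer–Villiger oxidation, in which the electron-rich aryl group bearing the ortho-aryloxy donor migrates to oxygen and the formate is cleaved by mild methanolysis, so the hydroxyl appears at B-6 next to the diaryl ether.

Step 4
Reactants: 6 A–B phenol; 7 trichloroethylene
Product: 9 1,5-bis(benzyloxy)-2-[3,5-bis(benzyloxy)phenoxy]-3-{[(E)-1,2-dichloroethenyl]oxy}benzene (A–B dichlorovinyl ether), via dichloroacetylene 8 (not isolated)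
Conditions: K2CO3, DMF, 70 °C
Reagents that add atoms: none
Why: Base-induced loss of HCl from trichloroethylene gives dichloroacetylene, to which the phenoxide adds anti (nucleophilic addition to a haloalkyne), the standard route to aryl (E)-1,2-dichlorovinyl ethers.

Step 5
Reactants: 9 A–B dichlorovinyl ether
Product: 12 triisopropyl{[2-(A–B aryloxy)ethynyl]oxy}silane (A–B aryloxy(triisopropylsilyloxy)acetylene), via lithium aryloxyacetylide 10 (not isolated), via lithium ynolate 11 (not isolated)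
Conditions: n-BuLi (2.1 equiv), THF, −78 °C; t-BuOOLi (from t-BuOOH, LiN(SiMe3)2), THF, −78 to 0 °C; TIPSOTf, −78 °C; neutral alumina filtration
Reagents that add atoms: tert-butyl hydroperoxide, CC(C)(C)OO; triisopropylsilyl trifluoromethanesulfonate, CC(C)[Si](OS(=O)(=O)C(F)(F)F)(C(C)C)C(C)C
Why: Proposed new method: n-BuLi should turn the dichlorovinyl ether into the lithium acetylide by elimination and chlorine–lithium exchange (known for ynol ethers), the acetylide carbon then attacks the O–O bond of lithium tert-butyl peroxide to give the ynolate, and the bulky silyl triflate traps it on oxygen; the closest known reaction is the oxidation of alkyl- and aryl-substituted lithium acetylides with lithium tert-butyl peroxide followed by O-silylation, which has not been shown for an oxygen-substituted acetylide.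

Step 6
Reactants: 13 2,4,6-trihydroxybenzaldehyde
Product: 14 2,4,6-tris(benzyloxy)benzaldehyde
Conditions: BnBr (3.6 equiv), K2CO3, DMF, 70 °C
Reagents that add atoms: benzyl bromide, BrCc1ccccc1
Why: Williamson ether synthesis, in which the formyl group lowers the nucleophilicity of the ring carbons so that O-benzylation should win over C-benzylation, and excess reagent at 70 °C also alkylates the two hydrogen-bonded ortho hydroxyls.

Step 7
Reactants: 14 2,4,6-tris(benzyloxy)benzaldehyde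
Product: 16 2,4,6-tris(benzyloxy)phenol, via 2,4,6-tris(benzyloxy)phenyl formate 15 (not isolated)
Conditions: mCPBA, CH2Cl2, 0 °C to rt; aq. Na2S2O3/NaHCO3 wash; then K2CO3 (cat.), MeOH, rt, Ar
Reagents that add atoms: 3-chloroperoxybenzoic acid, OOC(=O)c1cccc(Cl)c1
Why: Dakin-type Baeyer–Villiger oxidation of a 2,4,6-trialkoxybenzaldehyde, for which aryl migration is strongly favoured, followed by formate methanolysis.

Step 8
Reactants: 17 1-bromo-3,5-bis(benzyloxy)benzene
Product: 19 2-bromo-4,6-bis(benzyloxy)benzaldehyde, via iminium salt 18 (not isolated)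
Conditions: POCl3, DMF, 0 to 70 °C; then H2O
Reagents that add atoms: N,N-dimethylformamide, CN(C)C=O; water, O
Why: Vilsmeier–Haack formylation, which should go mainly para to one benzyloxy group and ortho to the other (next to bromine), the usual outcome for 5-substituted 1,3-dialkoxybenzenes, the minor isomer formylated between the two ethers being removed by chromatography.

Step 9
Reactants: 16 2,4,6-tris(benzyloxy)phenol; 19 2-bromo-4,6-bis(benzyloxy)benzaldehyde
Product: 20 2,4-bis(benzyloxy)-6-[2,4,6-tris(benzyloxy)phenoxy]benzaldehyde (D–E aldehyde)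
Conditions: CuI (20 mol %), picolinic acid (40 mol %), K3PO4, DMSO, 100 °C, Ar
Reagents that add atoms: none
Why: Ullmann-type copper-catalysed diaryl ether coupling of a 2,6-dialkoxyphenol, with the picolinic acid ligand chosen for hindered phenols and the ortho-formyl group activating the bromide.

Step 10
Reactants: 20 D–E aldehyde
Product: 22 2,4-bis(benzyloxy)-6-[2,4,6-tris(benzyloxy)phenoxy]phenol (D–E phenol; its aryl group is called the D–E aryl below), via D–E aryl formate 21 (not isolated)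
Conditions: mCPBA, CH2Cl2, 0 °C to rt; aq. Na2S2O3/NaHCO3 wash; then K2CO3 (cat.), MeOH, rt
Reagents that add atoms: 3-chloroperoxybenzoic acid, OOC(=O)c1cccc(Cl)c1
Why: Dakin-type Baeyer–Villiger oxidation of a 2,4,6-trioxygenated benzaldehyde then methanolysis, which places the free hydroxyl at D-1 between the benzyl ether and the ring-E ether.

Step 11
Reactants: 23 3-ethoxycyclobut-2-en-1-one
Product: 24 cyclobutane-1,3-dione
Conditions: 2 M aq. HCl, THF, 0 °C to rt
Reagents that add atoms: water, O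
Why: Acid hydrolysis of a vinylogous ester (addition of water at C-3 and loss of ethanol), the known preparation of cyclobutane-1,3-dione.

Step 12
Reactants: 24 cyclobutane-1,3-dione (2 equiv); 22 D–E phenol
Product: 26 3-(D–E aryloxy)cyclobut-2-en-1-one, via 3-chlorocyclobut-2-en-1-one 25 (not isolated)
Conditions: (COCl)2, DMF (cat.), CH2Cl2, 0 °C, N2 purge; then 22, Cs2CO3, MeCN, 0 °C to rt
Reagents that add atoms: none
Why: Vinylogous acid chloride formation from the enolised 1,3-dione and then addition–elimination of the phenoxide at C-3, which should be irreversible because chloride, unlike ethoxide, is a better leaving group than the aryloxide.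

Step 13
Reactants: 12 A–B aryloxy(triisopropylsilyloxy)acetylene (1.2 equiv); 26 3-(D–E aryloxy)cyclobut-2-en-1-one
Product: 31 nonabenzyl pentamer bearing a free hydroxyl at C-2 and a triisopropylsilyl ether at C-6 of ring C, via vinylketene 27 (not isolated), via vinylcyclobutenone 28 (not isolated), via dienylketene 29 (not isolated), via cyclohexadienone 30 (not isolated)
Conditions: PhMe (degassed), 90 °C then 110 °C, sealed tube, Ar
Reagents that add atoms: none
Why: Proposed new method: thermal 4π opening of cyclobutenone 26 gives vinylketene 27, whose ketene C=C bond adds (2+2) to the electron-rich alkyne 12 to give vinylcyclobutenone 28; a second 4π opening gives dienylketene 29, and 6π electrocyclisation gives cyclohexadienone 30, which tautomerises to phenol 31. The closest known reaction is the Danheiser benzannulation of cyclobutenones with triisopropylsilyloxyalkynes and alkoxyalkynes, which has not been run with a 1,2-dioxygenated alkyne or with a 3-aryloxycyclobutenone of this size. Ring C is closed by the 6π electrocyclic ring closure; the new bonds are C-1–C-2 and C-5–C-6 from the cycloaddition, while C-2–C-3 is the old cyclobutenone bond re-formed in the electrocyclisation. No stereocentre results, since the one sp3 carbon of 28 becomes part of the arene. The step needs one orientation in the (2+2) addition: the silyloxy oxygen should be the better donor because the lone pairs of the aryloxy oxygen are shared with ring B, so the alkyne carbon bearing the ring-B ether is the nucleophilic one and bonds to the ketene carbonyl carbon. This places the ring-B ether at C-1 between the new hydroxyl and the silyloxy group and para to the ring-D ether, and all other groups are benzyl and diaryl ethers that are inert at 110 °C.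

Step 14
Reactants: 31 silyl-protected nonabenzyl pentamer
Product: 32 nonabenzyl pentamer with free hydroxyls at C-2 and C-6 of ring C
Conditions: TBAF, AcOH, THF, 0 °C, Ar
Reagents that add atoms: none
Why: Fluoride-mediated cleavage of the aryl silyl ether (desilylation), with acetic acid buffering the phenoxide so that the electron-rich ring is not oxidised and the benzyl and diaryl ethers stay untouched.

Step 15
Reactants: 32 nonabenzyl pentamer diol
Product: 33 CNP0018313.0 (target pentamer)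
Conditions: H2 (1 atm), 10% Pd/C, THF/MeOH, rt; filtration and concentration under Ar
Reagents that add atoms: none
Why: Palladium-catalysed hydrogenolysis cleaves the nine benzylic C–O bonds under neutral reducing conditions that leave diaryl ethers intact and keep the free polyphenol from air oxidation.

**Compound list**

1 | 3,5-bis(benzyloxy)benzaldehyde | O=Cc1cc(OCc2ccccc2)cc(OCc2ccccc2)c1 | starting material
2 | 2-bromo-3,5-bis(benzyloxy)benzaldehyde | O=Cc1cc(OCc2ccccc2)cc(OCc2ccccc2)c1Br | intermediate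
3 | 3,5-bis(benzyloxy)phenol | Oc1cc(OCc2ccccc2)cc(OCc2ccccc2)c1 | starting material
4 | 3,5-bis(benzyloxy)-2-[3,5-bis(benzyloxy)phenoxy]benzaldehyde (A–B aldehyde) | O=Cc1cc(OCc2ccccc2)cc(OCc2ccccc2)c1Oc1cc(OCc2ccccc2)cc(OCc2ccccc2)c1 | intermediate
5 | 3,5-bis(benzyloxy)-2-[3,5-bis(benzyloxy)phenoxy]phenyl formate | O=COc1cc(OCc2ccccc2)cc(OCc2ccccc2)c1Oc1cc(OCc2ccccc2)cc(OCc2ccccc2)c1 | intermediate
6 | 3,5-bis(benzyloxy)-2-[3,5-bis(benzyloxy)phenoxy]phenol (A–B phenol) | Oc1cc(OCc2ccccc2)cc(OCc2ccccc2)c1Oc1cc(OCc2ccccc2)cc(OCc2ccccc2)c1 | intermediate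
7 | trichloroethylene | ClC=C(Cl)Cl | starting material
8 | dichloroacetylene | ClC#CCl | intermediate
9 | 1,5-bis(benzyloxy)-2-[3,5-bis(benzyloxy)phenoxy]-3-{[(E)-1,2-dichloroethenyl]oxy}benzene | Cl/C=C(/Cl)Oc1cc(OCc2ccccc2)cc(OCc2ccccc2)c1Oc1cc(OCc2ccccc2)cc(OCc2ccccc2)c1 | intermediate
10 | [2-(A–B aryloxy)ethynyl]lithium | [Li]C#COc1cc(OCc2ccccc2)cc(OCc2ccccc2)c1Oc1cc(OCc2ccccc2)cc(OCc2ccccc2)c1 | intermediate
11 | lithium 2-(A–B aryloxy)ethynolate | [Li]OC#COc1cc(OCc2ccccc2)cc(OCc2ccccc2)c1Oc1cc(OCc2ccccc2)cc(OCc2ccccc2)c1 | intermediate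
12 | triisopropyl{[2-(A–B aryloxy)ethynyl]oxy}silane | CC(C)[Si](C(C)C)(C(C)C)OC#COc1cc(OCc2ccccc2)cc(OCc2ccccc2)c1Oc1cc(OCc2ccccc2)cc(OCc2ccccc2)c1 | intermediate
13 | 2,4,6-trihydroxybenzaldehyde | O=Cc1c(O)cc(O)cc1O | starting material
14 | 2,4,6-tris(benzyloxy)benzaldehyde | O=Cc1c(OCc2ccccc2)cc(OCc2ccccc2)cc1OCc1ccccc1 | intermediate
15 | 2,4,6-tris(benzyloxy)phenyl formate | O=COc1c(OCc2ccccc2)cc(OCc2ccccc2)cc1OCc1ccccc1 | intermediate
16 | 2,4,6-tris(benzyloxy)phenol | Oc1c(OCc2ccccc2)cc(OCc2ccccc2)cc1OCc1ccccc1 | intermediate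
17 | 1-bromo-3,5-bis(benzyloxy)benzene | Brc1cc(OCc2ccccc2)cc(OCc2ccccc2)c1 | starting material
18 | N-{[2-bromo-4,6-bis(benzyloxy)phenyl]methylidene}-N-methylmethanaminium dichlorophosphate | C[N+](C)=Cc1c(Br)cc(OCc2ccccc2)cc1OCc1ccccc1.[O-]P(=O)(Cl)Cl | intermediate
19 | 2-bromo-4,6-bis(benzyloxy)benzaldehyde | O=Cc1c(Br)cc(OCc2ccccc2)cc1OCc1ccccc1 | intermediate
20 | 2,4-bis(benzyloxy)-6-[2,4,6-tris(benzyloxy)phenoxy]benzaldehyde (D–E aldehyde) | O=Cc1c(OCc2ccccc2)cc(OCc2ccccc2)cc1Oc1c(OCc2ccccc2)cc(OCc2ccccc2)cc1OCc1ccccc1 | intermediate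
21 | 2,4-bis(benzyloxy)-6-[2,4,6-tris(benzyloxy)phenoxy]phenyl formate | O=COc1c(OCc2ccccc2)cc(OCc2ccccc2)cc1Oc1c(OCc2ccccc2)cc(OCc2ccccc2)cc1OCc1ccccc1 | intermediate
22 | 2,4-bis(benzyloxy)-6-[2,4,6-tris(benzyloxy)phenoxy]phenol (D–E phenol) | Oc1c(OCc2ccccc2)cc(OCc2ccccc2)cc1Oc1c(OCc2ccccc2)cc(OCc2ccccc2)cc1OCc1ccccc1 | intermediate
23 | 3-ethoxycyclobut-2-en-1-one | CCOC1=CC(=O)C1 | starting material
24 | cyclobutane-1,3-dione | O=C1CC(=O)C1 | intermediate
25 | 3-chlorocyclobut-2-en-1-one | O=C1C=C(Cl)C1 | intermediate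
26 | 3-(D–E aryloxy)cyclobut-2-en-1-one | O=C1CC(Oc2c(OCc3ccccc3)cc(OCc3ccccc3)cc2Oc2c(OCc3ccccc3)cc(OCc3ccccc3)cc2OCc2ccccc2)=C1 | intermediate
27 | 3-(D–E aryloxy)buta-1,3-dien-1-one (vinylketene) | O=C=CC(=C)Oc1c(OCc2ccccc2)cc(OCc2ccccc2)cc1Oc1c(OCc2ccccc2)cc(OCc2ccccc2)cc1OCc1ccccc1 | intermediate
28 | racemic 2-(A–B aryloxy)-3-(triisopropylsilyloxy)-4-[1-(D–E aryloxy)ethenyl]cyclobut-2-en-1-one | O=C1C(Oc2cc(OCc3ccccc3)cc(OCc3ccccc3)c2Oc2cc(OCc3ccccc3)cc(OCc3ccccc3)c2)=C(O[Si](C(C)C)(C(C)C)C(C)C)C1C(=C)Oc1c(OCc2ccccc2)cc(OCc2ccccc2)cc1Oc1c(OCc2ccccc2)cc(OCc2ccccc2)cc1OCc1ccccc1 | intermediate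
29 | 2-(A–B aryloxy)-3-(triisopropylsilyloxy)-5-(D–E aryloxy)hexa-1,3,5-trien-1-one, ketene and aryloxyvinyl groups cis on the central double bond (dienylketene) | O=C=C(Oc1cc(OCc2ccccc2)cc(OCc2ccccc2)c1Oc1cc(OCc2ccccc2)cc(OCc2ccccc2)c1)/C(O[Si](C(C)C)(C(C)C)C(C)C)=C\C(=C)Oc1c(OCc2ccccc2)cc(OCc2ccccc2)cc1Oc1c(OCc2ccccc2)cc(OCc2ccccc2)cc1OCc1ccccc1 | intermediate
30 | 2-(A–B aryloxy)-3-(triisopropylsilyloxy)-5-(D–E aryloxy)cyclohexa-2,4-dien-1-one | O=C1CC(Oc2c(OCc3ccccc3)cc(OCc3ccccc3)cc2Oc2c(OCc3ccccc3)cc(OCc3ccccc3)cc2OCc2ccccc2)=CC(O[Si](C(C)C)(C(C)C)C(C)C)=C1Oc1cc(OCc2ccccc2)cc(OCc2ccccc2)c1Oc1cc(OCc2ccccc2)cc(OCc2ccccc2)c1 | intermediate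
31 | 2-(A–B aryloxy)-5-(D–E aryloxy)-3-(triisopropylsilyloxy)phenol (silyl-protected nonabenzyl pentamer) | Oc1cc(Oc2c(OCc3ccccc3)cc(OCc3ccccc3)cc2Oc2c(OCc3ccccc3)cc(OCc3ccccc3)cc2OCc2ccccc2)cc(O[Si](C(C)C)(C(C)C)C(C)C)c1Oc1cc(OCc2ccccc2)cc(OCc2ccccc2)c1Oc1cc(OCc2ccccc2)cc(OCc2ccccc2)c1 | intermediate
32 | 2-(A–B aryloxy)-5-(D–E aryloxy)benzene-1,3-diol (nonabenzyl pentamer diol) | Oc1cc(Oc2c(OCc3ccccc3)cc(OCc3ccccc3)cc2Oc2c(OCc3ccccc3)cc(OCc3ccccc3)cc2OCc2ccccc2)cc(O)c1Oc1cc(OCc2ccccc2)cc(OCc2ccccc2)c1Oc1cc(OCc2ccccc2)cc(OCc2ccccc2)c1 | intermediate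
33 | CNP0018313.0 | Oc1cc(O)cc(Oc2c(O)cc(O)cc2Oc2c(O)cc(Oc3c(O)cc(O)cc3Oc3c(O)cc(O)cc3O)cc2O)c1 | target

**Step count and risks**

Total steps: 15. Longest linear sequence: 8 steps (steps 6, 7, 9, 10, 12, 13, 14, 15; the A–B branch through steps 1 to 5 and 13 to 15 is equally long).

Steps most likely to fail:

1. Step 13 (Proposed new method). The (2+2) addition may run with the opposite orientation, because the donor difference between the silyloxy and the aryloxy oxygen is modest. The vinylketene may also be lost to dimerisation or to acylation of the product phenol before it meets the hindered alkyne. The fallback uses known chemistry only, gives up the benzannulation and brings in ring C as a preformed arene, setting out from D–E phenol 22. Double nucleophilic aromatic substitution of commercial 4-bromo-2,6-difluorobenzaldehyde with sodium benzyloxide (BnOH, NaH, DMF) would give 4-bromo-2,6-bis(benzyloxy)benzaldehyde F1. Ullmann coupling of 22 with F1 (CuI, picolinic acid, K3PO4, DMSO) would give the E–D–C trimer aldehyde F2. Dakin oxidation (mCPBA; then K2CO3, MeOH) via the trimer formate F3 would give the trimer phenol F4, with its hydroxyl at C-1 of ring C. A second Ullmann coupling, of F4 with bromoaldehyde 19, would give the tetramer aldehyde F5, and Dakin oxidation via the tetramer formate F6 would give the tetramer phenol F7 (hydroxyl at B-1). A third Ullmann coupling, of F7 with bromide 17, would give the undecabenzyl pentamer F8. Hydrogenolysis of F8 (H2, Pd/C) comes back to the route at target 33.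

2. Step 5 (Proposed new method). Oxygen transfer from the peroxide to the oxygen-substituted acetylide may be slower than ring lithiation next to the benzyloxy groups or decomposition of the acetylide. Silylation may also take place at carbon to give a silylketene, and the very electron-rich alkyne may hydrolyse on isolation. The fallback uses known chemistry only and needs no alkyne. It sets out from A–B phenol 6 and extends the chain towards ring E by the coupling and Dakin sequence of steps 2 and 3. Ullmann coupling of 6 with commercial 4-bromo-3,5-dimethoxybenzaldehyde (CuI, picolinic acid, K3PO4, DMSO) would give the A–B–C trimer aldehyde F9, with ring C as its dimethyl ether. Dakin oxidation via the trimer formate F10 would give the trimer phenol F11 (hydroxyl at C-4 of ring C). Coupling of F11 with bromoaldehyde 2 would give the tetramer aldehyde F12, and Dakin oxidation via the tetramer formate F13 would give the tetramer phenol F14 (hydroxyl at D-6). Coupling of F14 with a second portion of 2 would give the pentamer aldehyde F15, and Dakin oxidation via the pentamer formate F16 would give the pentamer phenol F17 (hydroxyl at E-2). Hydrogenolysis of the eight benzyl ethers of F17 (H2, Pd/C) would give the ring-C dimethyl ether F18. BBr3 (CH2Cl2, −78 °C to rt) would cleave the two methyl ethers and come back to the route at target 33.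

3. Step 12. The hindered phenoxide may attack the carbonyl carbon with ring cleavage, or the volatile, reactive chloroenone may be lost before it is trapped. The fallback builds the four-membered ring on the aryl ether instead of substituting a preformed ring, setting out from D–E phenol 22. Trichloroethylene 7 and K2CO3 in DMF would give the D–E (E)-1,2-dichlorovinyl ether F19. n-BuLi (THF, −78 °C) would give the lithium acetylide F20, protonated with methanol to the D–E aryl ethynyl ether F21. (2+2) cycloaddition of F21 with dichloroketene F22 (from trichloroacetyl chloride and Zn(Cu), Et2O) would give the 4,4-dichloro-3-(D–E aryloxy)cyclobutenone F23. Zn with AcOH and TMEDA in EtOH would remove both chlorines and come back to the route at cyclobutenone 26.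

**Further compounds**

F1 | step 13 | 4-bromo-2,6-bis(benzyloxy)benzaldehyde | O=Cc1c(OCc2ccccc2)cc(Br)cc1OCc1ccccc1
F2 | step 13 | 2,6-bis(benzyloxy)-4-(D–E aryloxy)benzaldehyde (E–D–C trimer aldehyde) | O=Cc1c(OCc2ccccc2)cc(Oc2c(OCc3ccccc3)cc(OCc3ccccc3)cc2Oc2c(OCc3ccccc3)cc(OCc3ccccc3)cc2OCc2ccccc2)cc1OCc1ccccc1
F3 | step 13 | 2,6-bis(benzyloxy)-4-(D–E aryloxy)phenyl formate (trimer formate) | O=COc1c(OCc2ccccc2)cc(Oc2c(OCc3ccccc3)cc(OCc3ccccc3)cc2Oc2c(OCc3ccccc3)cc(OCc3ccccc3)cc2OCc2ccccc2)cc1OCc1ccccc1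
F4 | step 13 | 2,6-bis(benzyloxy)-4-(D–E aryloxy)phenol (trimer phenol) | Oc1c(OCc2ccccc2)cc(Oc2c(OCc3ccccc3)cc(OCc3ccccc3)cc2Oc2c(OCc3ccccc3)cc(OCc3ccccc3)cc2OCc2ccccc2)cc1OCc1ccccc1
F5 | step 13 | 2,4-bis(benzyloxy)-6-[2,6-bis(benzyloxy)-4-(D–E aryloxy)phenoxy]benzaldehyde (tetramer aldehyde) | O=Cc1c(OCc2ccccc2)cc(OCc2ccccc2)cc1Oc1c(OCc2ccccc2)cc(Oc2c(OCc3ccccc3)cc(OCc3ccccc3)cc2Oc2c(OCc3ccccc3)cc(OCc3ccccc3)cc2OCc2ccccc2)cc1OCc1ccccc1
F6 | step 13 | 2,4-bis(benzyloxy)-6-[2,6-bis(benzyloxy)-4-(D–E aryloxy)phenoxy]phenyl formate (tetramer formate) | O=COc1c(OCc2ccccc2)cc(OCc2ccccc2)cc1Oc1c(OCc2ccccc2)cc(Oc2c(OCc3ccccc3)cc(OCc3ccccc3)cc2Oc2c(OCc3ccccc3)cc(OCc3ccccc3)cc2OCc2ccccc2)cc1OCc1ccccc1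
F7 | step 13 | 2,4-bis(benzyloxy)-6-[2,6-bis(benzyloxy)-4-(D–E aryloxy)phenoxy]phenol (tetramer phenol) | Oc1c(OCc2ccccc2)cc(OCc2ccccc2)cc1Oc1c(OCc2ccccc2)cc(Oc2c(OCc3ccccc3)cc(OCc3ccccc3)cc2Oc2c(OCc3ccccc3)cc(OCc3ccccc3)cc2OCc2ccccc2)cc1OCc1ccccc1
F8 | step 13 | undecabenzyl ether of the target pentamer | c1c(OCc2ccccc2)cc(OCc2ccccc2)cc1Oc1c(OCc2ccccc2)cc(OCc2ccccc2)cc1Oc1c(OCc2ccccc2)cc(Oc2c(OCc3ccccc3)cc(OCc3ccccc3)cc2Oc2c(OCc3ccccc3)cc(OCc3ccccc3)cc2OCc2ccccc2)cc1OCc1ccccc1
F9 | step 5 | 4-(A–B aryloxy)-3,5-dimethoxybenzaldehyde (A–B–C trimer aldehyde) | O=Cc1cc(OC)c(Oc2cc(OCc3ccccc3)cc(OCc3ccccc3)c2Oc2cc(OCc3ccccc3)cc(OCc3ccccc3)c2)c(OC)c1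
F10 | step 5 | 4-(A–B aryloxy)-3,5-dimethoxyphenyl formate (trimer formate) | O=COc1cc(OC)c(Oc2cc(OCc3ccccc3)cc(OCc3ccccc3)c2Oc2cc(OCc3ccccc3)cc(OCc3ccccc3)c2)c(OC)c1
F11 | step 5 | 4-(A–B aryloxy)-3,5-dimethoxyphenol (trimer phenol) | Oc1cc(OC)c(Oc2cc(OCc3ccccc3)cc(OCc3ccccc3)c2Oc2cc(OCc3ccccc3)cc(OCc3ccccc3)c2)c(OC)c1
F12 | step 5 | 3,5-bis(benzyloxy)-2-[4-(A–B aryloxy)-3,5-dimethoxyphenoxy]benzaldehyde (tetramer aldehyde) | O=Cc1cc(OCc2ccccc2)cc(OCc2ccccc2)c1Oc1cc(OC)c(Oc2cc(OCc3ccccc3)cc(OCc3ccccc3)c2Oc2cc(OCc3ccccc3)cc(OCc3ccccc3)c2)c(OC)c1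
F13 | step 5 | 3,5-bis(benzyloxy)-2-[4-(A–B aryloxy)-3,5-dimethoxyphenoxy]phenyl formate (tetramer formate) | O=COc1cc(OCc2ccccc2)cc(OCc2ccccc2)c1Oc1cc(OC)c(Oc2cc(OCc3ccccc3)cc(OCc3ccccc3)c2Oc2cc(OCc3ccccc3)cc(OCc3ccccc3)c2)c(OC)c1
F14 | step 5 | 3,5-bis(benzyloxy)-2-[4-(A–B aryloxy)-3,5-dimethoxyphenoxy]phenol (tetramer phenol) | Oc1cc(OCc2ccccc2)cc(OCc2ccccc2)c1Oc1cc(OC)c(Oc2cc(OCc3ccccc3)cc(OCc3ccccc3)c2Oc2cc(OCc3ccccc3)cc(OCc3ccccc3)c2)c(OC)c1
F15 | step 5 | 3,5-bis(benzyloxy)-2-{3,5-bis(benzyloxy)-2-[4-(A–B aryloxy)-3,5-dimethoxyphenoxy]phenoxy}benzaldehyde (pentamer aldehyde) | O=Cc1cc(OCc2ccccc2)cc(OCc2ccccc2)c1Oc1cc(OCc2ccccc2)cc(OCc2ccccc2)c1Oc1cc(OC)c(Oc2cc(OCc3ccccc3)cc(OCc3ccccc3)c2Oc2cc(OCc3ccccc3)cc(OCc3ccccc3)c2)c(OC)c1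
F16 | step 5 | 3,5-bis(benzyloxy)-2-{3,5-bis(benzyloxy)-2-[4-(A–B aryloxy)-3,5-dimethoxyphenoxy]phenoxy}phenyl formate (pentamer formate) | O=COc1cc(OCc2ccccc2)cc(OCc2ccccc2)c1Oc1cc(OCc2ccccc2)cc(OCc2ccccc2)c1Oc1cc(OC)c(Oc2cc(OCc3ccccc3)cc(OCc3ccccc3)c2Oc2cc(OCc3ccccc3)cc(OCc3ccccc3)c2)c(OC)c1
F17 | step 5 | 3,5-bis(benzyloxy)-2-{3,5-bis(benzyloxy)-2-[4-(A–B aryloxy)-3,5-dimethoxyphenoxy]phenoxy}phenol (pentamer phenol) | Oc1cc(OCc2ccccc2)cc(OCc2ccccc2)c1Oc1cc(OCc2ccccc2)cc(OCc2ccccc2)c1Oc1cc(OC)c(Oc2cc(OCc3ccccc3)cc(OCc3ccccc3)c2Oc2cc(OCc3ccccc3)cc(OCc3ccccc3)c2)c(OC)c1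
F18 | step 5 | target pentamer with methyl ethers at C-2 and C-6 of ring C | Oc1cc(O)cc(Oc2c(O)cc(O)cc2Oc2c(OC)cc(Oc3c(O)cc(O)cc3Oc3c(O)cc(O)cc3O)cc2OC)c1
F19 | step 12 | D–E aryl (E)-1,2-dichloroethenyl ether | Cl/C=C(/Cl)Oc1c(OCc2ccccc2)cc(OCc2ccccc2)cc1Oc1c(OCc2ccccc2)cc(OCc2ccccc2)cc1OCc1ccccc1
F20 | step 12 | [2-(D–E aryloxy)ethynyl]lithium | [Li]C#COc1c(OCc2ccccc2)cc(OCc2ccccc2)cc1Oc1c(OCc2ccccc2)cc(OCc2ccccc2)cc1OCc1ccccc1
F21 | step 12 | D–E aryl ethynyl ether | C#COc1c(OCc2ccccc2)cc(OCc2ccccc2)cc1Oc1c(OCc2ccccc2)cc(OCc2ccccc2)cc1OCc1ccccc1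
F22 | step 12 | dichloroketene | O=C=C(Cl)Cl
F23 | step 12 | 4,4-dichloro-3-(D–E aryloxy)cyclobut-2-en-1-one | O=C1C=C(Oc2c(OCc3ccccc3)cc(OCc3ccccc3)cc2Oc2c(OCc3ccccc3)cc(OCc3ccccc3)cc2OCc2ccccc2)C1(Cl)Cl
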